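**Time of reading.** The ash run is read at 32 min, the last time of the oak run, which had the same charge of starting material.

| setting | elm | oak | larch | birch | ash |
|---|---|---|---|---|---|
| starting material | 50.0 mM | 20.0 mM | 50.0 mM | 150 mM | 20.0 mM |
| target |  |  | 15.0 mM |  |  |
| time |  |  |  |  | 32 min |

| run | time / min | [target] / mM |
|---|---|---|
| elm run | 1.3 | 1.9 |
| elm run | 2.4 | 2.9 |
| elm run | 4.6 | 6.9 |
| elm run | 8.8 | 11.3 |
| elm run | 17 | 18.1 |
| elm run | 32 | 22.9 |
| oak run | 1.3 | 0.8 |
| oak run | 2.4 | 2.2 |
| oak run | 4.6 | 4.0 |
| oak run | 8.8 | 6.0 |
| oak run | 17 | 8.9 |
| oak run | 32 | 11.0 |
| larch run | 1.3 | 16.7 |
| larch run | 2.4 | 17.9 |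
| larch run | 4.6 | 19.8 |
| larch run | 8.8 | 24.2 |
| larch run | 17 | 28.6 |
| larch run | 32 | 31.5 |
| birch run | 1.3 | 4.0 |
| birch run | 2.4 | 7.6 |
| birch run | 4.6 | 13.9 |
| birch run | 8.8 | 23.5 |
| birch run | 17 | 36.4 |
| birch run | 32 | 48.6 |

(readings scatter by 0.3 mM)

- Overall: starting material -> target.
- Constant volume, constant temperature.
- Bound and free are read together.
- An order is taken over about fifteen percent of the charge, up and down.

* how the opening rate goes with [starting material] round the charge of the elm run: the exponent of the rate at two percent of starting material gone to target (one fixed amount of target, the same in the runs compared)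
* target in the ash run at 32 min, as a share of the starting material charged

By hand, the oak run's pace over its first 4.6 min, 0.870 mM/min, held to 32 min would give 27.8 mM of target, more than the 20.0 mM charged. The reading is 11.0 mM, so the rate falls along the way.

**Charge.** In a first-order flask, the birch run would make 7.50 times the target of the oak run in the same early time. At 4.6 min the readings give 3.48 times. Our reckoning divides the logarithm of the second ratio by that of the first; call this apparent order the charge exponent: 0.618. It spans a wider range than the one asked, with the elm charge inside it.

Integrate a rate that goes as starting material to this power, and the time to a given share goes as the charge to the power of one minus the exponent. An exponent of one gives a time constant free of the charge. As an estimate, ours puts the time to a given share in the elm run at 1.42 times that in the oak run.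

**Added target.** By hand, target charged at the start might push back. By 4.6 min the larch run adds 4.80 mM, less than the 6.9 mM of the elm run. The ash run starts without target, like the oak run.

**Our estimate.** With equal charges the factor is one, so we expect the oak share, 55.0%, with a scatter of 1.50% of the charge. The forecast gives 55% and an order of 0.6, calling ash “effectively a replicate”.

    starting material ⇌ target (0.07140 /min, 0.02376 /min)
    2 starting material ⇌ idle substrate dimer, settled at all times (23.90 /M)
    2 starting material → homo dimer (0.8520 /M/min)

**Result.** The flask gives an order of 0.68, above our exponent, and 55.4% for the ash run, 0.40 percentage points above the oak reading. At two percent of the elm charge turned, the rates are 0.83 mM/min in the oak run and 3.3 mM/min in the birch run. Our exponent's time factor was 1.42, and the elm run reaches a quarter of its charge at 9.87 min against 7.04 min for the oak run, a ratio of 1.40.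

All runs were generated by integration with made-up constants, and the scatter is random.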